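**Retrosynthetic overview**

- Feature used: the benzene ring (the only ring) carries para oxygens at C1 (free OH) and C4 (OMe), a methoxy at C2 next to C1, hydrogens at C3 and C5, and the C21 chain at C6. C1, C2, C3 and C4 coincide with the carbinol carbon, enol-ether carbon, ring CH and carbonyl carbon of an alkenyl adduct of methyl semisquarate; C5 and C6 come from a 1,1-disubstituted vinyl unit.
- End game: cleave the C1–O–Si bond last; before that, methylate the C4 hydroxyl that the ring expansion sets free.
- Key disconnection: the C4–C5 bond of the arene, made by thermal four-to-six ring expansion of a 4-alkenyl-4-silyloxycyclobutenone through a dienylketene.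
- Precursor assembly: tricos-1-en-2-yllithium (from 2-bromotricos-1-ene, made from 1-bromoeicosane and 2,3-dibromopropene) adds to methyl semisquarate (from dimethyl squarate), and the alkoxide is trapped with a silyl triflate.
- Ring order: the four-membered ring is bought in with dimethyl squarate; the benzene ring is formed once, in the key step.

Key step: step 4

Assumption on the chemistry: methyl semisquarate is taken to behave like its higher alkyl homologues, so that organolithium reagents add to the carbonyl next to the methoxy-bearing carbon. All cyclobutenone intermediates are racemic and their single stereocentre disappears in step 4.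

**Route**

Step 1
Reactants: 1 dimethyl squarate (3,4-dimethoxycyclobut-3-ene-1,2-dione)
Product: 3 3-methoxycyclobut-3-ene-1,2-dione (methyl semisquarate), via 4-hydroxy-2,3-dimethoxycyclobut-2-en-1-one 2 (not isolated)
Conditions: LiAlH(OtBu)3 (1.05 equiv), THF, −78 °C; then 6 M aq HCl, CH2Cl2, 0 °C to rt; used at once
Reagents that add atoms: water, O
Why: Chemoselective 1,2-hydride reduction of one squarate carbonyl by the bulky hydride, then acid-promoted ionisation of the allylic carbinol, capture by water at the methoxy-stabilised terminus and loss of methanol (allylic transposition of a vinylogous ester), the standard passage from dialkyl squarates to alkyl semisquarates.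

Step 2
Reactants: 4 1-bromoeicosane; 5 2,3-dibromopropene
Product: 7 2-bromotricos-1-ene, via eicosylmagnesium bromide 6 (not isolated)
Conditions: Mg, THF, 45 °C; then 5 (1.3 equiv), CuI (5 mol %), THF, 0 °C to rt
Reagents that add atoms: none
Why: Grignard formation followed by CuI-catalysed allylic substitution on 2,3-dibromopropene (SN2 and SN2' paths give the same product) leaves the vinylic bromide untouched, a standard synthesis of 2-bromo-1-alkenes.

Step 3
Reactants: 7 2-bromotricos-1-ene; 3 3-methoxycyclobut-3-ene-1,2-dione
Product: 10 4-[(tert-butyldimethylsilyl)oxy]-3-methoxy-4-(tricos-1-en-2-yl)cyclobut-2-en-1-one (racemic), via tricos-1-en-2-yllithium 8 (not isolated), via tertiary lithium alkoxide 9 (not isolated)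
Conditions: t-BuLi (2.0 equiv), THF/Et2O, −78 °C; cannulate into 3 (1.1 equiv), THF, −78 °C; then TBSOTf (1.3 equiv), −78 to −20 °C; NaHCO3 work-up
Reagents that add atoms: tert-butyldimethylsilyl trifluoromethanesulfonate, CC(C)(C)[Si](C)(C)OS(=O)(=O)C(F)(F)F
Why: Bromine–lithium exchange gives the alkenyllithium, which undergoes 1,2-addition to the more electrophilic C2 carbonyl of 3 (the C1 carbonyl is deactivated as a vinylogous ester), and the tertiary lithium alkoxide is O-silylated by the silyl triflate; the new quaternary carbinol centre forms as a racemate and is erased in step 4.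

Step 4
Reactants: 10 4-[(tert-butyldimethylsilyl)oxy]-3-methoxy-4-(tricos-1-en-2-yl)cyclobut-2-en-1-one
Product: 13 4-[(tert-butyldimethylsilyl)oxy]-3-heneicosyl-5-methoxyphenol, via Z-dienylketene 11 (not isolated), via cyclohexa-2,4-dienone 12 (not isolated)
Conditions: degassed toluene (0.02 M), 110 °C, argon
Reagents that add atoms: none
Why: Heating should cause conrotatory 4π-electrocyclic opening of the cyclobutenone C1–C4 bond to the (Z)-dienylketene 11, whose ketene carbon then bonds to the terminal =CH2 carbon in a disrotatory 6π-electrocyclisation to give cyclohexa-2,4-dienone 12, which enolises to phenol 13. The closest known reaction type is the Moore rearrangement of 4-alkenyl-4-alkoxy- or 4-silyloxycyclobutenones derived from squarate esters to hydroquinone monoethers. The six-membered ring closes in the 6π-electrocyclic mode with all six ring atoms already present, so the carbinol carbon becomes C1, the enol-ether carbon C2, the ring CH C3, the ketene carbon C4, the =CH2 carbon C5 and the chain-bearing carbon C6, the new bond being C4–C5. No stereocentre is created and the one in racemic 10 is destroyed. The step needs torquoselectivity: the alkenyl group must rotate inward so that it ends cis to the ketene, and the silyloxy donor on the same carbon secures this by its strong preference for outward rotation. Because the ketene-derived oxygen emerges as a free hydroxyl while the carbinol oxygen stays silylated, the two para oxygens leave the step chemically distinct.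

Step 5
Reactants: 13 4-[(tert-butyldimethylsilyl)oxy]-3-heneicosyl-5-methoxyphenol
Product: 14 tert-butyl(2-heneicosyl-4,6-dimethoxyphenoxy)dimethylsilane
Conditions: MeI, K2CO3 (anhydrous), acetone, 50 °C
Reagents that add atoms: iodomethane, CI
Why: Williamson ether synthesis on the unhindered phenoxide; the aryl silyl ether, flanked by methoxy and the long alkyl chain, should survive anhydrous carbonate in an aprotic solvent.

Step 6
Reactants: 14 tert-butyl(2-heneicosyl-4,6-dimethoxyphenoxy)dimethylsilane
Product: 15 6-n-heneicosyl-2,4-dimethoxyphenol (target)
Conditions: TBAF (1.1 equiv), AcOH (1.1 equiv), THF, 0 °C, argon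
Reagents that add atoms: none
Why: Fluoride-mediated cleavage of the aryl silyl ether, driven by Si–F bond formation; the acetic acid buffer protonates the electron-rich phenoxide at once and so should suppress its air oxidation.

**Compound list**

1 | dimethyl squarate (3,4-dimethoxycyclobut-3-ene-1,2-dione) | COC1=C(OC)C(=O)C1=O | starting material
2 | 4-hydroxy-2,3-dimethoxycyclobut-2-en-1-one (racemic) | COC1=C(OC)C(O)C1=O | intermediate
3 | 3-methoxycyclobut-3-ene-1,2-dione | COC1=CC(=O)C1=O | intermediate
4 | 1-bromoeicosane | CCCCCCCCCCCCCCCCCCCCBr | starting material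
5 | 2,3-dibromopropene | C=C(Br)CBr | starting material
6 | eicosylmagnesium bromide | CCCCCCCCCCCCCCCCCCCC[Mg]Br | intermediate
7 | 2-bromotricos-1-ene | C=C(Br)CCCCCCCCCCCCCCCCCCCCC | intermediate
8 | tricos-1-en-2-yllithium | [Li]C(=C)CCCCCCCCCCCCCCCCCCCCC | intermediate
9 | lithium 2-methoxy-4-oxo-1-(tricos-1-en-2-yl)cyclobut-2-en-1-olate (racemic) | [Li]OC1(C(=C)CCCCCCCCCCCCCCCCCCCCC)C(OC)=CC1=O | intermediate
10 | 4-[(tert-butyldimethylsilyl)oxy]-3-methoxy-4-(tricos-1-en-2-yl)cyclobut-2-en-1-one (racemic) | O=C1C=C(OC)C1(O[Si](C)(C)C(C)(C)C)C(=C)CCCCCCCCCCCCCCCCCCCCC | intermediate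
11 | (3Z)-4-[(tert-butyldimethylsilyl)oxy]-3-methoxy-5-methylidenehexacosa-1,3-dien-1-one | O=C=C/C(OC)=C(\C(=C)CCCCCCCCCCCCCCCCCCCCC)O[Si](C)(C)C(C)(C)C | intermediate
12 | 4-[(tert-butyldimethylsilyl)oxy]-5-heneicosyl-3-methoxycyclohexa-2,4-dien-1-one | O=C1C=C(OC)C(O[Si](C)(C)C(C)(C)C)=C(CCCCCCCCCCCCCCCCCCCCC)C1 | intermediate
13 | 4-[(tert-butyldimethylsilyl)oxy]-3-heneicosyl-5-methoxyphenol | Oc1cc(OC)c(O[Si](C)(C)C(C)(C)C)c(CCCCCCCCCCCCCCCCCCCCC)c1 | intermediate
14 | tert-butyl(2-heneicosyl-4,6-dimethoxyphenoxy)dimethylsilane | COc1cc(OC)c(O[Si](C)(C)C(C)(C)C)c(CCCCCCCCCCCCCCCCCCCCC)c1 | intermediate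
15 | 6-n-heneicosyl-2,4-dimethoxyphenol | CCCCCCCCCCCCCCCCCCCCCc1cc(OC)cc(OC)c1O | target

**Step count**

Total steps: 6. Longest linear sequence: 5 steps (step 2, 3, 4, 5, 6; the branch through step 1 is equally long).

**Steps most likely to fail, with fallbacks**

1. Step 3. The long-chain bromide or alkenyllithium may crystallise at −78 °C, so that exchange is incomplete and residual t-BuLi attacks the dione. The alkenyllithium may also add at the vinylogous ester carbonyl or deprotonate the ring CH, and silylation of the hindered alkoxide may stall. Fallback: make the alkenyllithium by a Shapiro reaction, which releases it in homogeneous solution at 0 °C. The fallback sets out from 4. Alkylation of ethyl acetoacetate with 4 (NaOEt, EtOH, reflux) should give ethyl 2-acetyldocosanoate F1. Saponification and decarboxylation (aq NaOH, then H2SO4, heat) should give tricosan-2-one F2. Condensation with 2,4,6-triisopropylbenzenesulfonyl hydrazide (THF/MeOH, cat. HCl) should give N'-(tricosan-2-ylidene)-2,4,6-triisopropylbenzenesulfonohydrazide F3. Treatment with n-BuLi (2.0 equiv) in THF/TMEDA at −78 °C and warming to 0 °C deprotonates the methyl group and expels sulfinate and dinitrogen. This comes back to the route at 8, which is added to 3 and silylated as in step 3, with extra silyl triflate to cover the sulfinate.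

2. Step 4. The silyl group may be lost or transferred between molecules at high temperature, the ketene may be intercepted (dimerisation, moisture) before ring closure, or inward rotation of the alkenyl group may be incomplete. Fallback: run the ring expansion on the free carbinol, the classical hydroxycyclobutenone variant, and differentiate the oxygens afterwards by sterics. The fallback sets out from 9. Quenching with aqueous NH4Cl instead of the silyl triflate should give 4-hydroxy-3-methoxy-4-(tricos-1-en-2-yl)cyclobut-2-en-1-one F4. Thermolysis in degassed toluene under argon should give 2-heneicosyl-6-methoxybenzene-1,4-diol F5. Mono-O-methylation (MeI 1.0 equiv, K2CO3, acetone, argon) should occur at the unhindered C4 hydroxyl, because the C1 hydroxyl is flanked by methoxy and heneicosyl. This comes back to the route at 15.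

3. Step 1. Over-reduction may occur, or the methyl vinylogous ester may hydrolyse during the acid treatment, with loss of the small, water-soluble product on work-up. Fallback: accept the hydrolysis and re-esterify. The fallback sets out from 2. Complete hydrolysis in aqueous HCl should give semisquaric acid (3-hydroxycyclobut-3-ene-1,2-dione) F6, isolated by evaporation. O-methylation with trimethyl orthoformate in refluxing methanol, the conditions that esterify squaric acid, comes back to the route at 3.

**Further compounds**

F1 | step 3 | ethyl 2-acetyldocosanoate | CCCCCCCCCCCCCCCCCCCCC(C(C)=O)C(=O)OCC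
F2 | step 3 | tricosan-2-one | CC(=O)CCCCCCCCCCCCCCCCCCCCC
F3 | step 3 | N'-(tricosan-2-ylidene)-2,4,6-triisopropylbenzenesulfonohydrazide | CC(=NNS(=O)(=O)c1c(C(C)C)cc(C(C)C)cc1C(C)C)CCCCCCCCCCCCCCCCCCCCC
F4 | step 4 | 4-hydroxy-3-methoxy-4-(tricos-1-en-2-yl)cyclobut-2-en-1-one (racemic) | O=C1C=C(OC)C1(O)C(=C)CCCCCCCCCCCCCCCCCCCCC
F5 | step 4 | 2-heneicosyl-6-methoxybenzene-1,4-diol | Oc1cc(OC)c(O)c(CCCCCCCCCCCCCCCCCCCCC)c1
F6 | step 1 | semisquaric acid (3-hydroxycyclobut-3-ene-1,2-dione) | OC1=CC(=O)C1=O
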